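**Retrosynthetic overview**

1. Ring A carries C1 CO2Me, C2 O-aryl, C3 OMe, C4 Cl, C5 OH and C6 H. Its ether carbon C2 lies between C1 and C3 and para to the C5 oxygen, so ring A is the aromatised form of a 2,5-cyclohexadienone with C2 as spiro carbon. The diaryl ether acid then comes from retro-Claisen opening of a spiro[benzofuran-3-one/cyclohexadienone] at the furanone C3–C2 bond (C3 becomes the CO2H of ring B), with MOM removal last.
2. The C4 chlorine is put on the spiro dienone, at the α-carbon of its β-methoxy enone.
3. The spiro dienone comes from double Michael addition of the C2 methylene of 4-(methoxymethoxy)-6-methylbenzofuran-3(2H)-one to both alkyne termini of methyl 6-methoxy-4-oxohexa-2,5-diynoate (forms C2–C1 and C2–C3).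
4. The benzofuranone comes from orcinol (bis-MOM ether, C2 lithiation, chloroacetylation, mono-deprotection, ring closure). The diynone comes from methoxyethyne and methyl 4-oxobut-2-ynoate, then oxidation.
5. Ring order: ring B is aromatic from the start; the furanone ring closes in step 3; ring A closes in step 8 and is aromatised in step 10, when the furanone is opened again.

Key step: step 8

Remark: the target has no stereocentre. The diynol, the mono-adduct and the spiro dienones are racemic and drawn as one enantiomer; diastereomer mixtures are written without descriptors. Methyl 4-hydroxybut-2-ynoate and 2-chloro-N-methoxy-N-methylacetamide are taken as purchased materials.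

**Route**

Step 1
Reactants: 1 orcinol (5-methylbenzene-1,3-diol, anhydrous)
Product: 2 1,3-bis(methoxymethoxy)-5-methylbenzene
Conditions: MOMCl (2.5 equiv), i-Pr2NEt (3 equiv), CH2Cl2, 0 °C to rt
Reagents that add atoms: chloromethyl methyl ether (MOMCl), COCCl
Why: Both phenols are alkylated by the reactive α-chloro ether in the presence of the hindered amine base (Williamson-type MOM protection), which also installs the two ortho-directing groups used in step 2.

Step 2
Reactants: 2 1,3-bis(methoxymethoxy)-5-methylbenzene; 3 2-chloro-N-methoxy-N-methylacetamide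
Product: 5 2-chloro-1-[2,6-bis(methoxymethoxy)-4-methylphenyl]ethan-1-one, via aryllithium 4 (not isolated)
Conditions: n-BuLi (1.05 equiv), THF, 0 °C; then 3, −78 to 0 °C; aq. NH4Cl
Reagents that add atoms: none
Why: Directed ortho-metalation: the two MOM ethers jointly direct n-BuLi to C2 between them, and the aryllithium acylates the Weinreb amide through a chelated tetrahedral adduct that survives until the quench (Weinreb ketone synthesis), so the α-chloro ketone is not attacked a second time.

Step 3
Reactants: 5 2-chloro-1-[2,6-bis(methoxymethoxy)-4-methylphenyl]ethan-1-one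
Product: 7 4-(methoxymethoxy)-6-methyl-1-benzofuran-3(2H)-one, via mono-MOM phenol 6 (not isolated)
Conditions: HCl (cat.), MeOH, 0 °C to rt; then NaOAc (3 equiv), 60 °C
Reagents that add atoms: none
Why: Acid-catalysed transacetalisation to methanol removes one MOM group ortho to the ketone, after which the new O–H···O=C hydrogen bond slows loss of the second (the known selective mono-deprotection of 2,6-bis(MOM-oxy)aryl ketones), and the acetate-buffered phenol then displaces chloride in a 5-exo-tet intramolecular Williamson etherification, the classical closure of benzofuran-3(2H)-ones; the weak base avoids aldol self-condensation of the product.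

Step 4
Reactants: 8 methyl 4-hydroxybut-2-ynoate
Product: 9 methyl 4-oxobut-2-ynoate
Conditions: MnO2 (activated, excess), CH2Cl2, rt; filtered, solution used at once
Reagents that add atoms: none
Why: Activated MnO2 oxidises propargylic alcohols to ynals under neutral heterogeneous conditions without touching the ester, and filtration gives a solution of the sensitive aldehyde that is used directly.

Step 5
Reactants: 10 chloroacetaldehyde dimethyl acetal (2-chloro-1,1-dimethoxyethane)
Product: 12 methoxyethyne, via sodium methoxyacetylide 11 (not isolated)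
Conditions: NaNH2 (3 equiv), liq. NH3, −33 °C; then cold sat. aq. NaCl, −60 °C; distilled into cold THF
Reagents that add atoms: none
Why: Threefold use of NaNH2: elimination of methanol from the acetal, dehydrochlorination of the resulting chloro enol ether and deprotonation give the alkoxyacetylide (the classical alkoxyacetylene synthesis), and cold brine releases the volatile ynol ether free of amine.

Step 6
Reactants: 12 methoxyethyne; 9 methyl 4-oxobut-2-ynoate
Product: 14 methyl 4-hydroxy-6-methoxyhexa-2,5-diynoate (racemic), via lithium methoxyacetylide 13 (not isolated)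
Conditions: n-BuLi, THF, −78 °C; then added to 9 (1.1 equiv), THF, −78 °C; aq. NH4Cl, −78 °C
Reagents that add atoms: none
Why: 1,2-Addition of a lithium acetylide to an aldehyde: at −78 °C with inverse addition the hard acetylide attacks the formyl group much faster than the ester or the alkyne, no amine is present to add to the ynoate, and the new carbinol centre is racemic and is removed in step 7.

Step 7
Reactants: 14 methyl 4-hydroxy-6-methoxyhexa-2,5-diynoate
Product: 15 methyl 6-methoxy-4-oxohexa-2,5-diynoate
Conditions: MnO2 (activated, excess), CH2Cl2, 0 °C; filtered, solvent exchanged cold to THF, used at once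
Reagents that add atoms: none
Why: MnO2 oxidation of a doubly propargylic alcohol to the ketone, the same neutral method by which alkoxyethynyl carbinols are converted to alkoxyethynyl ketones, avoiding the acid that would trigger Meyer–Schuster rearrangement of the ynol ether carbinol.

Step 8
Reactants: 7 4-(methoxymethoxy)-6-methyl-1-benzofuran-3(2H)-one; 15 methyl 6-methoxy-4-oxohexa-2,5-diynoate
Product: 17 methyl 6'-methoxy-4-(methoxymethoxy)-6-methyl-3,4'-dioxo-3H-spiro[1-benzofuran-2,1'-cyclohexa-2',5'-diene]-2'-carboxylate (racemic), via mono-Michael adduct 16 (not isolated)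
Conditions: KOtBu (0.15 equiv), THF/t-BuOH, −40 to 0 °C, 15 added slowly; AcOH quench
Reagents that add atoms: none
Why: Proposed new method: tert-butoxide forms the C2 enolate of 7 (an aromatic 3-oxidobenzofuran, hence easily generated), which adds to the ester-bearing alkyne carbon of 15, the position β to the central ketone; proton transfer gives adduct 16, whose still acidic C2–H is removed again so that the enolate closes onto the methoxy-bearing alkyne carbon and returns the base. The closest known reaction types are the alkoxide-catalysed double Michael spiroannulation of benzofuran-3(2H)-ones with alkoxyethynyl vinyl ketones and the double hetero-Michael additions to 1,4-diyn-3-ones that give 4-pyranone-type rings; new here is a carbon nucleophile forming both bonds to a bis-alkynyl ketone, which gives the cross-conjugated dienone directly. Ring A closes in the 6-endo-dig mode, which needs the furanone and the ynone carbonyl cis on the alkene of 16; in the extended enolate of 16 that alkene is a single bond, so the E and Z forms interconvert under the conditions. The spiro carbon is the only new stereocentre, nothing controls it, and the racemate is accepted because step 10 turns this carbon into an sp2 ring carbon. The step needs bond formation β to the ketone on both arms (not β to the ester) and C- rather than O-attack of the enolate: the ketone is the stronger acceptor, the methoxy group polarises its alkyne in the same sense, only this mode leads to a six-membered ring, and catalytic base, low temperature and slow addition of 15 limit oligomerisation of the diynone.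

Step 9
Reactants: 17 methyl 6'-methoxy-4-(methoxymethoxy)-6-methyl-3,4'-dioxo-3H-spiro[1-benzofuran-2,1'-cyclohexa-2',5'-diene]-2'-carboxylate
Product: 18 methyl 5'-chloro-6'-methoxy-4-(methoxymethoxy)-6-methyl-3,4'-dioxo-3H-spiro[1-benzofuran-2,1'-cyclohexa-2',5'-diene]-2'-carboxylate (racemic)
Conditions: NCS (1.05 equiv), MeCN, 0 °C to rt, dark, no acid
Reagents that add atoms: N-chlorosuccinimide (NCS), O=C1CCC(=O)N1Cl
Why: Electrophilic α-chlorination of a vinylogous ester: C5' is the β-carbon of the enol ether C6'(OMe)=C5' and the most nucleophilic carbon, attack gives a methoxy-stabilised oxocarbenium ion that loses H+ to restore the enone, whereas C3' belongs to an electron-poor ene-ester and ring B, whose two oxygen donors are conjugated with the coplanar C3 ketone, should react more slowly with NCS in the absence of acid.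

Step 10
Reactants: 18 methyl 5'-chloro-6'-methoxy-4-(methoxymethoxy)-6-methyl-3,4'-dioxo-3H-spiro[1-benzofuran-2,1'-cyclohexa-2',5'-diene]-2'-carboxylate
Product: 19 2-[3-chloro-4-hydroxy-2-methoxy-6-(methoxycarbonyl)phenoxy]-6-(methoxymethoxy)-4-methylbenzoic acid
Conditions: NaHCO3 (3 equiv), THF/H2O, rt to 40 °C; then 1 M HCl to pH 3, 0 °C
Reagents that add atoms: water, O
Why: Retro-Claisen-type C–C cleavage known for spiro grisadienediones: hydroxide adds to the C3 ketone and the tetrahedral intermediate expels the spiro carbon because the leaving group is the aromatic ring-A phenoxide, so C3 becomes the carboxylate of ring B, the spiro stereocentre disappears, and the methyl ester and MOM ether are untouched at this pH.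

Step 11
Reactants: 19 2-[3-chloro-4-hydroxy-2-methoxy-6-(methoxycarbonyl)phenoxy]-6-(methoxymethoxy)-4-methylbenzoic acid
Product: 20 2-[3-chloro-4-hydroxy-2-methoxy-6-(methoxycarbonyl)phenoxy]-6-hydroxy-4-methylbenzoic acid (target CNP0130950.0)
Conditions: HCl (cat.), MeOH, 40 °C
Reagents that add atoms: none
Why: Acid-catalysed acetal exchange with methanol cleaves the aryl MOM ether, which is activated by the ortho carboxyl group, while the methyl ester (degenerate exchange), the diaryl ether, the aryl chloride and the doubly ortho-substituted, esterification-resistant benzoic acid are unaffected.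

**Compound list**

1 | orcinol (5-methylbenzene-1,3-diol) | Cc1cc(O)cc(O)c1 | starting material
2 | 1,3-bis(methoxymethoxy)-5-methylbenzene | COCOc1cc(C)cc(OCOC)c1 | intermediate
3 | 2-chloro-N-methoxy-N-methylacetamide | CON(C)C(=O)CCl | starting material
4 | [2,6-bis(methoxymethoxy)-4-methylphenyl]lithium | [Li]c1c(OCOC)cc(C)cc1OCOC | intermediate (not isolated)
5 | 2-chloro-1-[2,6-bis(methoxymethoxy)-4-methylphenyl]ethan-1-one | COCOc1cc(C)cc(OCOC)c1C(=O)CCl | intermediate
6 | 2-chloro-1-[2-hydroxy-6-(methoxymethoxy)-4-methylphenyl]ethan-1-one | COCOc1cc(C)cc(O)c1C(=O)CCl | intermediate (not isolated)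
7 | 4-(methoxymethoxy)-6-methyl-1-benzofuran-3(2H)-one | Cc1cc(OCOC)c2C(=O)COc2c1 | intermediate
8 | methyl 4-hydroxybut-2-ynoate | OCC#CC(=O)OC | starting material
9 | methyl 4-oxobut-2-ynoate | O=CC#CC(=O)OC | intermediate
10 | chloroacetaldehyde dimethyl acetal (2-chloro-1,1-dimethoxyethane) | COC(CCl)OC | starting material
11 | sodium methoxyacetylide | COC#C[Na] | intermediate (not isolated)
12 | methoxyethyne | COC#C | intermediate
13 | lithium methoxyacetylide | COC#C[Li] | intermediate (not isolated)
14 | methyl 4-hydroxy-6-methoxyhexa-2,5-diynoate (racemic, one enantiomer drawn) | COC#C[C@@H](O)C#CC(=O)OC | intermediate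
15 | methyl 6-methoxy-4-oxohexa-2,5-diynoate | COC#CC(=O)C#CC(=O)OC | intermediate
16 | methyl (2E)-6-methoxy-2-[4-(methoxymethoxy)-6-methyl-3-oxo-2,3-dihydro-1-benzofuran-2-yl]-4-oxohex-2-en-5-ynoate (racemic, one enantiomer drawn; E/Z interconverting) | COC#CC(=O)/C=C(/C(=O)OC)[C@H]1Oc2cc(C)cc(OCOC)c2C1=O | intermediate (not isolated)
17 | methyl 6'-methoxy-4-(methoxymethoxy)-6-methyl-3,4'-dioxo-3H-spiro[1-benzofuran-2,1'-cyclohexa-2',5'-diene]-2'-carboxylate (racemic, one enantiomer drawn) | COC(=O)C1=CC(=O)C=C(OC)[C@@]12Oc1cc(C)cc(OCOC)c1C2=O | intermediate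
18 | methyl 5'-chloro-6'-methoxy-4-(methoxymethoxy)-6-methyl-3,4'-dioxo-3H-spiro[1-benzofuran-2,1'-cyclohexa-2',5'-diene]-2'-carboxylate (racemic, one enantiomer drawn) | COC(=O)C1=CC(=O)C(Cl)=C(OC)[C@@]12Oc1cc(C)cc(OCOC)c1C2=O | intermediate
19 | 2-[3-chloro-4-hydroxy-2-methoxy-6-(methoxycarbonyl)phenoxy]-6-(methoxymethoxy)-4-methylbenzoic acid | COC(=O)c1cc(O)c(Cl)c(OC)c1Oc1cc(C)cc(OCOC)c1C(=O)O | intermediate
20 | 2-[3-chloro-4-hydroxy-2-methoxy-6-(methoxycarbonyl)phenoxy]-6-hydroxy-4-methylbenzoic acid | COC(=O)c1cc(O)c(Cl)c(OC)c1Oc1cc(C)cc(O)c1C(=O)O | target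

**Step count**

Total: 11 steps. Longest linear sequence: 7 steps (steps 1, 2, 3, 8, 9, 10, 11; the diynone branch through steps 5, 6, 7 is equally long).

**Steps most likely to fail**

1. Step 8 (proposed new method). The catalytic base may be consumed by oligomerisation of the diynone, the enolate may add through oxygen, or adduct 16 may be captured by a second diynone before the 6-endo-dig closure.
Fallback, known chemistry, setting out from 7 and 13 and returning at 17: lithium methoxyacetylide 13 is added at −78 °C to purchased methyl (E)-4-oxobut-2-enoate to give methyl (E)-4-hydroxy-6-methoxyhex-2-en-5-ynoate F1. MnO2 in CH2Cl2 oxidises it to methyl (E)-6-methoxy-4-oxohex-2-en-5-ynoate F2. KOtBu-catalysed double Michael addition of 7 to this alkoxyethynyl vinyl ketone (the established form of the spiroannulation; both bonds again form β to the ketone) should give methyl 2'-methoxy-4-(methoxymethoxy)-6-methyl-3,4'-dioxo-3H-spiro[1-benzofuran-2,1'-cyclohex-2'-ene]-6'-carboxylate F3 as a diastereomer mixture that does not matter. Dehydrogenation of its CH(CO2Me)–CH2 unit next to the ketone (SeO2, t-BuOH, reflux, the classical dehydrogenation of 1,4-dicarbonyl compounds) gives 17.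

2. Step 9. Electrophilic chlorination of ring B at C5 or C7 may compete with attack at C5', or a second chlorine may be introduced.
Fallback, setting out from 17 and returning at 20: the MOM group is removed under anhydrous conditions (Me3SiBr, CH2Cl2, −30 °C) to give methyl 4-hydroxy-6'-methoxy-6-methyl-3,4'-dioxo-3H-spiro[1-benzofuran-2,1'-cyclohexa-2',5'-diene]-2'-carboxylate F4. Acetylation (Ac2O, pyridine) gives the 4-acetoxy compound F5, in which the ester oxygen is a far weaker donor than the acetal ether, so ring B is deactivated. NCS should then chlorinate only the enol-ether carbon to give methyl 4-acetoxy-5'-chloro-6'-methoxy-6-methyl-3,4'-dioxo-3H-spiro[1-benzofuran-2,1'-cyclohexa-2',5'-diene]-2'-carboxylate F6. Aqueous NaHCO3 in THF, then warming with aqueous K2CO3, opens the spiro ketone as in step 10 and hydrolyses the aryl acetate, giving target 20 directly.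

3. Step 6. The doubly activated ynal 9 may polymerise before or during the addition, or suffer conjugate attack at the ynoate instead of 1,2-addition.
Fallback, setting out from 13 and returning at 14, with the ester introduced last: 13 is added to purchased, stable 3-(trimethylsilyl)prop-2-ynal to give 1-methoxy-5-(trimethylsilyl)penta-1,4-diyn-3-ol F7. The hydroxyl is silylated (TBSCl, imidazole, DMF) to tert-butyl{[1-methoxy-5-(trimethylsilyl)penta-1,4-diyn-3-yl]oxy}dimethylsilane F8. K2CO3 in MeOH removes only the alkynyl silyl group to give tert-butyl[(1-methoxypenta-1,4-diyn-3-yl)oxy]dimethylsilane F9. Deprotonation of the terminal alkyne (n-BuLi, THF, −78 °C) and trapping with ClCO2Me gives methyl 4-[(tert-butyldimethylsilyl)oxy]-6-methoxyhexa-2,5-diynoate F10. TBAF buffered with AcOH (THF, 0 °C) releases carbinol 14.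

**Further compounds**

F1 | step 8 | methyl (E)-4-hydroxy-6-methoxyhex-2-en-5-ynoate (racemic, one enantiomer drawn) | COC#C[C@@H](O)/C=C/C(=O)OC
F2 | step 8 | methyl (E)-6-methoxy-4-oxohex-2-en-5-ynoate | COC#CC(=O)/C=C/C(=O)OC
F3 | step 8 | methyl 2'-methoxy-4-(methoxymethoxy)-6-methyl-3,4'-dioxo-3H-spiro[1-benzofuran-2,1'-cyclohex-2'-ene]-6'-carboxylate (racemic diastereomer mixture) | COC(=O)C1CC(=O)C=C(OC)C12Oc1cc(C)cc(OCOC)c1C2=O
F4 | step 9 | methyl 4-hydroxy-6'-methoxy-6-methyl-3,4'-dioxo-3H-spiro[1-benzofuran-2,1'-cyclohexa-2',5'-diene]-2'-carboxylate (racemic, one enantiomer drawn) | COC(=O)C1=CC(=O)C=C(OC)[C@@]12Oc1cc(C)cc(O)c1C2=O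
F5 | step 9 | methyl 4-acetoxy-6'-methoxy-6-methyl-3,4'-dioxo-3H-spiro[1-benzofuran-2,1'-cyclohexa-2',5'-diene]-2'-carboxylate (racemic, one enantiomer drawn) | COC(=O)C1=CC(=O)C=C(OC)[C@@]12Oc1cc(C)cc(OC(C)=O)c1C2=O
F6 | step 9 | methyl 4-acetoxy-5'-chloro-6'-methoxy-6-methyl-3,4'-dioxo-3H-spiro[1-benzofuran-2,1'-cyclohexa-2',5'-diene]-2'-carboxylate (racemic, one enantiomer drawn) | COC(=O)C1=CC(=O)C(Cl)=C(OC)[C@@]12Oc1cc(C)cc(OC(C)=O)c1C2=O
F7 | step 6 | 1-methoxy-5-(trimethylsilyl)penta-1,4-diyn-3-ol (racemic, one enantiomer drawn) | COC#C[C@@H](O)C#C[Si](C)(C)C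
F8 | step 6 | tert-butyl{[1-methoxy-5-(trimethylsilyl)penta-1,4-diyn-3-yl]oxy}dimethylsilane (racemic, one enantiomer drawn) | COC#C[C@@H](O[Si](C)(C)C(C)(C)C)C#C[Si](C)(C)C
F9 | step 6 | tert-butyl[(1-methoxypenta-1,4-diyn-3-yl)oxy]dimethylsilane (racemic, one enantiomer drawn) | COC#C[C@@H](O[Si](C)(C)C(C)(C)C)C#C
F10 | step 6 | methyl 4-[(tert-butyldimethylsilyl)oxy]-6-methoxyhexa-2,5-diynoate (racemic, one enantiomer drawn) | COC#C[C@@H](O[Si](C)(C)C(C)(C)C)C#CC(=O)OC
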